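**Plan**

1. Cuts (azulene numbering of the target): first the allylic C–O bond of the vanillate; then the two ring bonds C3a–C4 and C5–C6, which removes the C4–C5 unit as ethene and, once C3a and C6 are joined, leaves a pentalenone; then the three bonds of that cyclopentenone (Pauson–Khand) back to an acyclic 1,6-enyne; then the enyne to 3-methylbutanal and methyl vinyl ketone.
2. Enabling feature: the seven-membered ring holds an unsubstituted CH2–CH2 (C4–C5) between C3a, an alkene carbon of the cyclopentene, and C6, which carries the oxygenated one-carbon branch. C3a and C6 can therefore be the β- and α-carbons of a 2-(methoxycarbonyl)cyclopentenone (ring B) fused to the cyclopentane (ring A). Ethene adds across them, and the C3a–C6 bond is then broken, the electron pair going to the β-keto ester and the positive charge to the future alkene carbon.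
3. Forward order: rings A and B form together (Pauson–Khand), then the cyclobutane ([2+2]); the seven-membered ring arises when the bond shared by the cyclobutane and ring B is cleaved; redox adjustment and esterification finish.
4. Stereochemistry: C8a is the only stereocentre of the target. It is set in the Pauson–Khand step by the isopropyl-bearing centre, which comes from an organocatalytic Michael addition and is erased when C3=C3a forms.

Key step: step 6

Remark: the cobalt-mediated cyclisation is assumed to follow the usual exo preference of a propargylic substituent (isopropyl cis to the angular methyl); the (R) aldehyde 3 is chosen on that basis, and the sense is not secured for this substitution pattern.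

**Step 1**
Reactants: 1 3-methylbutanal; 2 but-3-en-2-one
Product: 3 (2R)-5-oxo-2-(propan-2-yl)hexanal
Conditions: (R)-2-[methoxy(diphenyl)methyl]pyrrolidine (5 mol%), ethyl 3,4-dihydroxybenzoate (20 mol%), neat, 4 °C
Reagents that add atoms: none
Why: Enamine-catalysed Michael addition of an aldehyde to an enone; the E-enamine should be attacked on the face away from the diphenyl(methoxy)methyl group, which sets C2 as R.

**Step 2**
Reactants: 3 (2R)-5-oxo-2-(propan-2-yl)hexanal
Product: 4 (5R)-7,7-dibromo-5-(propan-2-yl)hept-6-en-2-one
Conditions: CBr4, PPh3, CH2Cl2, 0 °C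
Reagents that add atoms: carbon tetrabromide, BrC(Br)(Br)Br
Why: Ramirez dibromo-olefination (first half of the Corey–Fuchs sequence) is selective for the aldehyde over the methyl ketone and needs no base, so the α-stereocentre should survive.

**Step 3**
Reactants: 4 (5R)-7,7-dibromo-5-(propan-2-yl)hept-6-en-2-one
Product: 5 (3R)-1,1-dibromo-6-methyl-3-(propan-2-yl)hepta-1,6-diene
Conditions: Ph3PCH3Br, KN(SiMe3)2, THF, −78 → 0 °C
Reagents that add atoms: methyltriphenylphosphonium bromide, C[P+](c1ccccc1)(c1ccccc1)c1ccccc1.[Br-]
Why: Wittig methylenation of the methyl ketone by the unstabilised ylide; the stereocentre is remote from the carbonyl and not at risk.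

**Step 4**
Reactants: 5 (3R)-1,1-dibromo-6-methyl-3-(propan-2-yl)hepta-1,6-diene
Product: 7 methyl (4R)-7-methyl-4-(propan-2-yl)oct-7-en-2-ynoate, via lithium acetylide 6 (not isolated)
Conditions: n-BuLi (2.1 equiv), THF, −78 → −20 °C; ClCO2Me, −78 → 0 °C
Reagents that add atoms: methyl chloroformate, COC(=O)Cl
Why: Second half of the Corey–Fuchs reaction (Br/Li exchange, 1,2-shift to the alkyne, deprotonation) gives the acetylide, which is C-acylated by the chloroformate.

**Step 5**
Reactants: 7 methyl (4R)-7-methyl-4-(propan-2-yl)oct-7-en-2-ynoate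
Product: 9 methyl (3aR,6R)-3a-methyl-2-oxo-6-(propan-2-yl)-2,3,3a,4,5,6-hexahydropentalene-1-carboxylate, via alkyne hexacarbonyldicobalt complex 8 (not isolated)
Conditions: Co2(CO)8 (1.1 equiv), ClCH2CH2Cl, 23 °C; n-BuSMe (3.5 equiv), 83 °C
Reagents that add atoms: dicobalt octacarbonyl (source of the ring CO), [Co].[Co].[C-]#[O+].[C-]#[O+].[C-]#[O+].[C-]#[O+].[C-]#[O+].[C-]#[O+].[C-]#[O+].[C-]#[O+]
Why: Intramolecular Pauson–Khand reaction (alkyne complexation, alkene insertion, CO insertion, reductive elimination) closes rings A and B and makes the quaternary centre; the propargylic isopropyl group should take the exo position of the cobaltacycle, away from the ester-bearing alkyne terminus, which places it cis to the angular methyl and sets C3a as R, and the minor C3a epimer is removed by chromatography under neutral conditions.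

**Step 6**
Reactants: 9 methyl (3aR,6R)-3a-methyl-2-oxo-6-(propan-2-yl)-2,3,3a,4,5,6-hexahydropentalene-1-carboxylate; 10 ethene
Product: 11 methyl (1R,4R,7R,10R)-7-methyl-5-oxo-10-(propan-2-yl)tricyclo[5.3.0.0(1,4)]decane-4-carboxylate
Conditions: hν (medium-pressure Hg lamp, uranium-glass filter, λ > 330 nm), ethene (saturated solution), CH2Cl2, −78 °C
Reagents that add atoms: none
Why: Excitation of the 2-(methoxycarbonyl)cyclopentenone and intersystem crossing give the triplet enone, whose β-carbon (C6a of 9) bonds to ethene to form a triplet 1,4-biradical that closes at C1 after spin inversion. The closest known reaction type is the enone–alkene [2+2] photocycloaddition of cyclopentenones with ethene, the first half of de Mayo-type two-carbon ring expansions. The only ring closed is the cyclobutane, formed by intermolecular (2+2) annulation through recombination of the 1,4-biradical. The two new stereocentres (C1 and C4 of 11) are fixed by ring strain: the cyclobutane must be cis-fused to ring B and rings A and B must stay cis-fused, so ethene can only add to the enone face that carries the angular methyl of the existing quaternary centre. The step needs chemoselectivity for the enone C=C and freedom from secondary photolysis; 9 has no other alkene, ethene is symmetric so no regiochemistry arises, and the long-wavelength filter keeps the saturated ketone product out of the light.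

**Step 7**
Reactants: 11 methyl (1R,4R,7R,10R)-7-methyl-5-oxo-10-(propan-2-yl)tricyclo[5.3.0.0(1,4)]decane-4-carboxylate
Product: 14 methyl (8aR)-8a-methyl-7-oxo-3-(propan-2-yl)-1,2,4,5,6,7,8,8a-octahydroazulene-6-carboxylate, via tertiary iodide 12 (not isolated), via silyl enol ether 13 (not isolated)
Conditions: Me3SiI, CH2Cl2, −20 → 0 °C; DBU, 0 → 23 °C; aq HCl work-up
Reagents that add atoms: none
Why: Iodotrimethylsilane opening of an acyl cyclobutane (the counterpart of the opening of cyclopropyl ketones to γ-iodo ketones): O-silylation triggers SN1-type heterolysis of the strained C1–C4 bond between the bis-acceptor carbon and the tertiary carbon, dehydroiodination toward C10–H should give the tetrasubstituted (Zaitsev) alkene, and acid frees the β-keto ester, which completes the five-to-seven ring expansion and erases the relay centre at C10.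

**Step 8**
Reactants: 14 methyl (8aR)-8a-methyl-7-oxo-3-(propan-2-yl)-1,2,4,5,6,7,8,8a-octahydroazulene-6-carboxylate
Product: 15 methyl (8aR)-7-hydroxy-8a-methyl-3-(propan-2-yl)-1,2,4,5,6,7,8,8a-octahydroazulene-6-carboxylate
Conditions: NaBH4, MeOH, 0 °C
Reagents that add atoms: none
Why: Borohydride reduction of the ketone of a β-keto ester; the configuration of the new carbinol is immaterial because it is eliminated in the next step.

**Step 9**
Reactants: 15 methyl (8aR)-7-hydroxy-8a-methyl-3-(propan-2-yl)-1,2,4,5,6,7,8,8a-octahydroazulene-6-carboxylate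
Product: 17 methyl (8aR)-8a-methyl-3-(propan-2-yl)-1,2,4,5,8,8a-hexahydroazulene-6-carboxylate, via mesylate 16 (not isolated)
Conditions: MsCl, Et3N, CH2Cl2, 0 °C; DBU, 23 °C
Reagents that add atoms: none
Why: Mesylation, then E1cB elimination through the ester enolate; only C6–H is acidic, so the double bond can form only between C6 and C7, which fixes the position of the trisubstituted alkene.

**Step 10**
Reactants: 17 methyl (8aR)-8a-methyl-3-(propan-2-yl)-1,2,4,5,8,8a-hexahydroazulene-6-carboxylate
Product: 18 [(8aR)-8a-methyl-3-(propan-2-yl)-1,2,4,5,8,8a-hexahydroazulen-6-yl]methanol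
Conditions: i-Bu2AlH (2.5 equiv), CH2Cl2, −78 → 0 °C; potassium sodium tartrate work-up
Reagents that add atoms: none
Why: 1,2-Reduction of an α,β-unsaturated ester to the allylic alcohol by the aluminium hydride, which leaves both alkenes untouched.

**Step 11**
Reactants: 18 [(8aR)-8a-methyl-3-(propan-2-yl)-1,2,4,5,8,8a-hexahydroazulen-6-yl]methanol; 19 4-hydroxy-3-methoxybenzoic acid
Product: 20 [(8aR)-8a-methyl-3-(propan-2-yl)-1,2,4,5,8,8a-hexahydroazulen-6-yl]methyl 4-hydroxy-3-methoxybenzoate
Conditions: PPh3, DIAD, THF, 0 → 23 °C
Reagents that add atoms: none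
Why: Mitsunobu esterification; the carboxylic acid is the stronger acid and its carboxylate displaces the primary allylic oxyphosphonium by SN2, while the less acidic phenol should stay free, as is known for phenolic acids.

**Compound list**

1 | 3-methylbutanal | CC(C)CC=O | starting material
2 | but-3-en-2-one (methyl vinyl ketone) | CC(=O)C=C | starting material
3 | (2R)-5-oxo-2-(propan-2-yl)hexanal | CC(C)[C@H](C=O)CCC(C)=O | intermediate
4 | (5R)-7,7-dibromo-5-(propan-2-yl)hept-6-en-2-one | CC(C)[C@H](C=C(Br)Br)CCC(C)=O | intermediate
5 | (3R)-1,1-dibromo-6-methyl-3-(propan-2-yl)hepta-1,6-diene | CC(C)[C@H](C=C(Br)Br)CCC(C)=C | intermediate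
6 | lithium (3R)-6-methyl-3-(propan-2-yl)hept-6-en-1-yn-1-ide | CC(C)[C@H](C#C[Li])CCC(C)=C | intermediate
7 | methyl (4R)-7-methyl-4-(propan-2-yl)oct-7-en-2-ynoate | CC(C)[C@H](C#CC(=O)OC)CCC(C)=C | intermediate
8 | hexacarbonyldicobalt complex of alkyne 7 (Co2(CO)6 bridging the triple bond; written as its components) | CC(C)[C@H](C#CC(=O)OC)CCC(C)=C.[Co].[Co].[C-]#[O+].[C-]#[O+].[C-]#[O+].[C-]#[O+].[C-]#[O+].[C-]#[O+] | intermediate
9 | methyl (3aR,6R)-3a-methyl-2-oxo-6-(propan-2-yl)-2,3,3a,4,5,6-hexahydropentalene-1-carboxylate (isopropyl cis to the angular methyl) | COC(=O)C1=C2[C@@H](C(C)C)CC[C@]2(C)CC1=O | intermediate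
10 | ethene | C=C | starting material
11 | methyl (1R,4R,7R,10R)-7-methyl-5-oxo-10-(propan-2-yl)tricyclo[5.3.0.0(1,4)]decane-4-carboxylate (cyclobutane cis-fused to ring B, its CH2 at C1 cis to the angular methyl) | COC(=O)[C@@]12C(=O)C[C@@]3(C)CC[C@H](C(C)C)[C@@]13CC2 | intermediate
12 | methyl (3R,8aR)-3a-iodo-8a-methyl-3-(propan-2-yl)-7-[(trimethylsilyl)oxy]-1,2,3,3a,4,5,8,8a-octahydroazulene-6-carboxylate (C3a not defined) | COC(=O)C1=C(O[Si](C)(C)C)C[C@@]2(C)CC[C@H](C(C)C)C2(I)CC1 | intermediate
13 | methyl (8aR)-8a-methyl-3-(propan-2-yl)-7-[(trimethylsilyl)oxy]-1,2,4,5,8,8a-hexahydroazulene-6-carboxylate | COC(=O)C1=C(O[Si](C)(C)C)C[C@@]2(C)CCC(C(C)C)=C2CC1 | intermediate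
14 | methyl (8aR)-8a-methyl-7-oxo-3-(propan-2-yl)-1,2,4,5,6,7,8,8a-octahydroazulene-6-carboxylate (C6 epimers and enol form) | COC(=O)C1CCC2=C(C(C)C)CC[C@]2(C)CC1=O | intermediate
15 | methyl (8aR)-7-hydroxy-8a-methyl-3-(propan-2-yl)-1,2,4,5,6,7,8,8a-octahydroazulene-6-carboxylate (mixture at C6 and C7) | COC(=O)C1CCC2=C(C(C)C)CC[C@]2(C)CC1O | intermediate
16 | methyl (8aR)-7-(methanesulfonyloxy)-8a-methyl-3-(propan-2-yl)-1,2,4,5,6,7,8,8a-octahydroazulene-6-carboxylate | COC(=O)C1CCC2=C(C(C)C)CC[C@]2(C)CC1OS(C)(=O)=O | intermediate
17 | methyl (8aR)-8a-methyl-3-(propan-2-yl)-1,2,4,5,8,8a-hexahydroazulene-6-carboxylate | COC(=O)C1=CC[C@@]2(C)CCC(C(C)C)=C2CC1 | intermediate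
18 | [(8aR)-8a-methyl-3-(propan-2-yl)-1,2,4,5,8,8a-hexahydroazulen-6-yl]methanol | OCC1=CC[C@@]2(C)CCC(C(C)C)=C2CC1 | intermediate
19 | 4-hydroxy-3-methoxybenzoic acid (vanillic acid) | COc1cc(C(=O)O)ccc1O | starting material
20 | [(8aR)-8a-methyl-3-(propan-2-yl)-1,2,4,5,8,8a-hexahydroazulen-6-yl]methyl 4-hydroxy-3-methoxybenzoate | COc1cc(C(=O)OCC2=CC[C@@]3(C)CCC(C(C)C)=C3CC2)ccc1O | target

**Totals and risks**

Total step count: 11. Longest linear sequence: 11 steps (1 → 20).

Steps most likely to fail:

Step 7. The tertiary cation or iodide may lose a proton toward the seven-membered ring instead of toward the isopropyl-bearing carbon, or undergo a 1,2-shift from the neighbouring quaternary carbon before elimination. Fallback, from 11 directly to 14: thermolysis of 11 (o-dichlorobenzene, sealed tube, about 200 °C, or flash vacuum pyrolysis) as a concerted retro-ene ring opening, the reverse of a Conia-ene cyclisation. In 11 the ester carbonyl is cis to C10 on the cyclobutane and the C10 hydrogen points to the same side, so the hydrogen can pass to oxygen through a six-membered transition state as the C1–C4 bond breaks. No ion is formed, the alkene can only arise at C10, and the enol tautomerises to 14. No new compound arises on this way (F0).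

Step 5. Facial selectivity of the alkene insertion may be low or reversed, since the isopropyl group is pushed exo only by the modest allylic strain against the ester while it meets the angular methyl on that face; insertion of the electron-poor alkyne complex may also be sluggish. Fallback, from 5 back to 9: n-BuLi then Me3SiCl gives trimethyl[(3R)-6-methyl-3-(propan-2-yl)hept-6-en-1-yn-1-yl]silane F1. Its Co2(CO)8-mediated cyclisation, where the bulky silyl group on the alkyne terminus enforces the exo placement much more strongly, gives the silyl enone F2. ICl then effects ipso-iododesilylation to the iodo enone F3, and methoxycarbonylation (Pd(PPh3)4, CO, MeOH, Et3N) returns to 9.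

Step 6. Bond formation at the β-carbon, which lies next to the quaternary centre and creates three contiguous fully substituted carbons, may be slow, so that decay of the excited enone and secondary photolysis of the product compete. Fallback, from 9 back to 11: irradiation in neat (Z)-1,2-dichloroethene, a partner proven on hindered bicyclic enones and usable at high concentration, gives the dichlorocyclobutane F4. Zinc in ethanol removes the two chlorines to give the cyclobutene F5, and hydrogenation (H2, palladium on carbon, EtOAc) returns to 11.

**Further compounds**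

F1 | step 5 | trimethyl[(3R)-6-methyl-3-(propan-2-yl)hept-6-en-1-yn-1-yl]silane | CC(C)[C@H](C#C[Si](C)(C)C)CCC(C)=C
F2 | step 5 | silyl enone, the (3aR,6R) analogue of 9 that carries SiMe3 in place of CO2Me | C[Si](C)(C)C1=C2[C@@H](C(C)C)CC[C@]2(C)CC1=O
F3 | step 5 | iodo enone, the (3aR,6R) analogue of 9 that carries iodine in place of CO2Me | IC1=C2[C@@H](C(C)C)CC[C@]2(C)CC1=O
F4 | step 6 | 2,3-dichloro derivative of 11 (epimers at the two CHCl carbons) | COC(=O)[C@@]12C(=O)C[C@@]3(C)CC[C@H](C(C)C)[C@@]13C(Cl)C2Cl
F5 | step 6 | 2,3-didehydro derivative of 11 (cyclobutene) | COC(=O)[C@@]12C(=O)C[C@@]3(C)CC[C@H](C(C)C)[C@@]13C=C2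
F0 | step 7 | none | none
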